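**Conventions.** Isoflavone numbering (O1, C2, C3, C4, C4a–C8a, C1'–C6') is used for all intermediates, cyclic or not. ArB stands for the protected ring B group 2,4-bis(methoxymethoxy)-5-(2-methylbut-3-en-2-yl)-3-(3-methylbut-2-en-1-yl)phenyl, SMILES fragment `*c1cc(C(C)(C)C=C)c(OCOC)c(CC=C(C)C)c1OCOC`. "Prenyl" means 3-methylbut-2-en-1-yl and "MOM" means methoxymethyl.

## Analysis of the target

The target, compound 25, is an isoflavone: a 4H-chromen-4-one (rings A and C) that carries ring B at C3. Ring A is a phloroglucinol unit with hydroxyls at C5 and C7 and its third oxygen as O1, while ring B is pentasubstituted, with hydroxyls at C2' and C4', a prenyl group at C3' between them, a 2-methylbut-3-en-2-yl (1,1-dimethylallyl) group at C5', and hydrogen only at C6'. There is no stereocentre and the C3–C1' axis is not configurationally stable, so any sp3 centre made on the way only has to be erasable. The sensitive parts are the four phenols (the C5 hydroxyl is chelated to the C4 carbonyl), the prenyl double bond, and the terminal vinyl group on a quaternary benzylic carbon. Under acid the prenyl group adds a neighbouring phenol to give a chroman, and it is also attacked by electrophilic halogen and oxidant sources. The synthesis is hard for two reasons: two isomeric five-carbon units must be placed on defined carbons of ring B, and the crowded, electron-rich ring B must be joined to C3 while ring C is built without strong acid, hydrogenation or unselective oxidants. The plan rests on the fact that the C4 carbonyl carbon is bonded to C4a of the phloroglucinol ring, so that C4–C4a can be made by a C4a carbanion attacking a carboxyl carbon; with C2–C3 left saturated until the end, the substrate is a plain 3-aryloxy-2-arylpropanoic acid.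

## Retrosynthetic reasoning

**25 from 24.** The four phenols are unmasked last, by cutting four O–CH2OMe bonds. Acetal ethers are chosen because they survive bases, organolithiums and hydride-free oxidations and fall to dilute acid. Benzyl ethers would need hydrogenolysis, which saturates both alkenes, and methyl ethers would need Lewis acids that cyclise the prenyl phenol.

**24 from 20.** The C2=C3 double bond is taken back to a C2–C3 single bond. This makes C2 and C3 ordinary sp3 carbons for the ring closure and turns C3 into a racemic centre that need not be controlled, since it vanishes again. The forward step must take out two hydrogens next to a ketone without touching the prenyl and vinyl groups.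

**20 from 16.** Ring C is opened at C4–C4a. This cut separates a ring A phenol from a ring B propanoic acid and leaves the hindered C3–C1' bond to be made early, at the stage of a simple benzylic carbon. A Friedel–Crafts closure in the same sense would need acid, which the acetals and the prenyl group do not tolerate. The polarity is therefore kept but the conditions inverted: C4a becomes an aryllithium and C4 a carboxylate. A bromine at C4a is required, because deprotonative lithiation of this ring would go to the carbon between the two acetal oxygens (C6) and cannot be run on a free acid anyway. The carboxylate form is chosen over an ester because it resists deprotonation at C3 and so protects against loss of the aryloxide by elimination.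

**16 from 15, and 15 from 11 plus 14.** The acid is taken back to its methyl ester, and the ester is cut at the alkyl O1–C2 bond. This gives the primary alcohol 11 and the bromophenol 14, two fragments of similar size that are joined under neutral, dehydrative conditions. The forward reaction must substitute at the primary carbon faster than the β-hydroxy ester dehydrates.

**11 from 10.** The C2–C3 bond is cut, removing a one-carbon electrophile. The arylacetic ester 10 has the only acidic C–H in the molecule, so the forward hydroxymethylation needs only catalytic base.

**10 from 9, 8 and 6.** The C3–C4 bond is cut: the carboxyl carbon is added to the aldehyde 6 as a nitrile carbon, and the nitrile 8 is hydrolysed to the acid 9 and esterified. Every step of this homologation is basic, which suits the acetals and the alkenes.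

**6 from 5, 4, 3, and 1 plus 2.** A 1,1-dimethylallyl group ortho to a phenolic oxygen is the mark of an aromatic Claisen rearrangement of an O-prenyl ether, so the C5' substituent of 5 is traced to the ether 4. The rearrangement has to go to C5' and not to C3', so C3' is filled first with its prenyl group by C-alkylation of 1 with 2, which gives 3. The aldehyde of 1 does double duty. Its hydrogen bond to the C2' hydroxyl leaves only the C4' hydroxyl free for etherification, and it later becomes C3 of the chain.

**14 from 13 and 12.** The bromophenol 14 is cut at C–Br and at two acetal C–O bonds back to the triol 12. The two positions ortho to the free hydroxyl of 13 are equivalent, so only ortho-versus-para selectivity has to be secured in the bromination.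

## Alternatives that were turned down

**Alternative 1:** Ring B itself is disconnected, at C5'–C6' and C3'–C4'. In the forward key step the enolate of the ester A2, methyl 3,3-dimethylpent-4-enoate, adds to the vinyl ketone A3, 7-methylocta-1,6-dien-3-one, and the resulting ketone enolate then attacks the ester carbon. This closes ring B as the dione A1, 4-(2-methylbut-3-en-2-yl)-2-prenylcyclohexane-1,3-dione, which would later be dehydrogenated to the aromatic level.
- For it: both five-carbon groups are placed by the choice of the acyclic partners A2 and A3, so no isomer mixture and no high-temperature rearrangement arise. On regiocontrol of ring B it is stronger than steps 1–3 of the chosen route.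
- Against it: the enolate of A2 sits next to a quaternary carbon and must add 1,4 to A3, a vinyl ketone that polymerises easily. A1 is at the wrong oxidation level, and dehydrogenating a 2,4-dialkylated cyclohexane-1,3-dione with palladium on carbon, iodine or quinones is doubtful next to a prenyl and a vinyl group. After that, C1' is still a C–H, and the whole of ring C and the union with ring A remain unsolved.
- Comparison: it spends its key step on the half of the problem that classical phenol chemistry already solves in four steps from commercial 1. The chosen strategy gives up some regiochemical elegance on ring B and puts its key step on the bond that joins the rings.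

**Alternative 2:** Ring C is cut at C3–C4 and O1–C8a. The enamine A5, the morpholine enamine of the arylacetaldehyde A7 (2-(ArB)acetaldehyde), is C-acylated by the acid chloride A6, 2-fluoro-4,6-bis(methoxymethoxy)benzoyl chloride. Aqueous base then hydrolyses the acylated enamine, and the enol oxygen displaces fluoride to close ring C. The product A4 is the tetrakis(methoxymethyl) ether of the target, the same compound as 24.
- For it: it is convergent, forms two bonds of ring C in one flask and arrives directly at the isoflavone oxidation level of A4. On step count after the key step, and in avoiding selenium, it is stronger than the chosen route. The fluorine of A6 fixes the ring A regiochemistry as surely as bromine does.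
- Against it: both partners are fragile. A5 has to be made from A7, an electron-rich arylacetaldehyde with an ortho acetal that is prone to self-condensation and hard to release without acid. A6 is a doubly ortho-substituted acid chloride that must be made and used in the presence of two acid-labile acetals, with hydrogen chloride formed in both operations. The acylating carbon of A6 is also deactivated by two donor oxygens and hindered on both sides.
- Comparison: the chosen strategy is one to two steps longer at the end. In exchange it works with storable esters, acids and phenols, and it forms every bond between the halves under neutral or basic conditions.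

**Alternative 3:** Ring B is cut at C2'–C3', C4'–C5' and C1'–C2' and built on a finished chromone by a Danheiser benzannulation. The chromonyl diazo enone A9 is irradiated and undergoes Wolff rearrangement to a vinylketene, which adds the prenyl siloxyalkyne A10 by [2+2] cycloaddition; four-electron ring opening and six-electron ring closure follow. The product A8 is the 4'-O-triisopropylsilyl-5,7-bis-O-methoxymethyl derivative of the target, with the C2' phenol free.
- For it: the pentasubstituted ring B of A8 is made in one operation, with its substitution pattern dictated by the mechanism and the two ring B oxygens differentiated. On convergence and on ring B regiocontrol it is clearly stronger than the chosen route.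
- Against it: the diazo carbon of A9 is attached to a quaternary allylic carbon, so diazo transfer is hindered and 1,2-shifts can compete with the Wolff rearrangement. The chromone ring of A9 is itself a light-absorbing enone. A10 is a skipped enyne ynol ether that needs its own multistep synthesis. A8 carries a triisopropylsilyloxy group wedged between two bulky carbon substituents. The step of highest risk would fall on the two most elaborate intermediates.
- Comparison: the chosen strategy takes a longer, classical path to ring B from commercial aromatics. It confines its risk to one ring closure of a known type on a substrate reached by standard reactions.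

Key step: step 13

## Route

Step 1
Reactants: 1 2,4-dihydroxybenzaldehyde; 2 prenyl bromide (1-bromo-3-methylbut-2-ene)
Product: 3 2,4-dihydroxy-3-(3-methylbut-2-en-1-yl)benzaldehyde
Conditions: 2 (1 equiv), 10% aq. KOH, 0 °C → rt; chromatography
Reagents that add atoms: prenyl bromide (compound 2), CC(C)=CCBr
Why: C-alkylation of an ambident phenoxide in water, where the solvated oxygens react slowly and the carbon between the two oxygens (C3) is the most nucleophilic; the 3-prenyl isomer should be the main C-alkylated product, in modest amount, beside separable O-ethers and the 5-isomer.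

Step 2
Reactants: 3 2,4-dihydroxy-3-(3-methylbut-2-en-1-yl)benzaldehyde; 2 prenyl bromide
Product: 4 2-hydroxy-3-(3-methylbut-2-en-1-yl)-4-[(3-methylbut-2-en-1-yl)oxy]benzaldehyde
Conditions: 2 (1.1 equiv), K2CO3, acetone, reflux
Reagents that add atoms: prenyl bromide (compound 2), CC(C)=CCBr
Why: Williamson etherification; the C2 hydroxyl is held in a hydrogen bond to the aldehyde and is less acidic and less nucleophilic, so only the C4 hydroxyl should react.

Step 3
Reactants: 4 2-hydroxy-3-(3-methylbut-2-en-1-yl)-4-[(3-methylbut-2-en-1-yl)oxy]benzaldehyde
Product: 5 2,4-dihydroxy-5-(2-methylbut-3-en-2-yl)-3-(3-methylbut-2-en-1-yl)benzaldehyde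
Conditions: N,N-diethylaniline, 180 °C, sealed tube
Reagents that add atoms: none
Why: Aromatic Claisen rearrangement; the [3,3] shift delivers the allyl unit with allylic transposition to an ortho carbon, and since C3 is blocked only the dienone formed at C5 can tautomerise to a phenol; the amine solvent buffers traces of acid that would cyclise the product.

Step 4
Reactants: 5 2,4-dihydroxy-5-(2-methylbut-3-en-2-yl)-3-(3-methylbut-2-en-1-yl)benzaldehyde
Product: 6 2,4-bis(methoxymethoxy)-5-(2-methylbut-3-en-2-yl)-3-(3-methylbut-2-en-1-yl)benzaldehyde (ArB–CHO)
Conditions: NaH (3 equiv), MOMCl (3 equiv), DMF, 0 °C → rt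
Reagents that add atoms: chloromethyl methyl ether (MOMCl), COCCl
Why: O-alkylation of the sodium phenoxides with a reactive α-chloro ether; full deprotonation with NaH overcomes both the hydrogen bond at the C2 hydroxyl and the crowding at the C4 hydroxyl.

Step 5
Reactants: 6 ArB–CHO
Product: 8 2-(ArB)acetonitrile, via N-formyl tosylenamine 7 (not isolated)
Conditions: TosMIC, KOt-Bu, DME, −40 °C; then MeOH, reflux
Reagents that add atoms: p-toluenesulfonylmethyl isocyanide (TosMIC), Cc1ccc(cc1)S(=O)(=O)C[N+]#[C-]
Why: Van Leusen reductive cyanation of an aldehyde; the TosMIC anion adds to the carbonyl, cyclises and ring-opens at low temperature to the N-formyl enamine 7, which methanol then deformylates, after which loss of sulfinate and tautomerisation give the nitrile with one added carbon; the medium is basic throughout, so acetals and alkenes are safe.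

Step 6
Reactants: 8 2-(ArB)acetonitrile
Product: 9 2-(ArB)acetic acid
Conditions: KOH, EtOH–H2O, reflux; then 1 M HCl, 0 °C, to pH 3, immediate extraction
Reagents that add atoms: potassium hydroxide, [K+].[OH-]; water, O
Why: Alkaline nitrile hydrolysis through the amide; acetals and alkenes are inert to hydroxide, and the cold, brief acidification to pH 3 should not cleave the MOM ethers.

Step 7
Reactants: 9 2-(ArB)acetic acid
Product: 10 methyl 2-(ArB)acetate
Conditions: MeI, K2CO3, DMF, rt
Reagents that add atoms: iodomethane, CI
Why: SN2 O-alkylation of the carboxylate; no acid is needed, and the weak base does not C-methylate the arylacetate.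

Step 8
Reactants: 10 methyl 2-(ArB)acetate
Product: 11 methyl rac-3-hydroxy-2-(ArB)propanoate
Conditions: (CH2O)n, NaOMe (cat.), DMSO, rt
Reagents that add atoms: formaldehyde (from paraformaldehyde), C=O
Why: Aldol-type hydroxymethylation of an arylacetate enolate, the classical route to tropic acid esters; the adduct is more hindered than 10, so mono-addition should prevail at room temperature, and the new C3 centre forms as the racemate, which is all that is needed.

Step 9
Reactants: 12 phloroglucinol (benzene-1,3,5-triol)
Product: 13 3,5-bis(methoxymethoxy)phenol
Conditions: NaH (2.0 equiv), MOMCl (2.0 equiv), DMF, 0 °C → rt; chromatography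
Reagents that add atoms: chloromethyl methyl ether (MOMCl), COCCl
Why: Statistical O-alkylation of a threefold symmetric triol; the bis-ether should be the main component at two equivalents and is separated from mono- and tris-ether, the first of which can be resubmitted.

Step 10
Reactants: 13 3,5-bis(methoxymethoxy)phenol
Product: 14 2-bromo-3,5-bis(methoxymethoxy)phenol
Conditions: NBS (1.0 equiv), i-Pr2NH (cat.), CH2Cl2, −78 °C → 0 °C
Reagents that add atoms: N-bromosuccinimide, O=C1CCC(=O)N1Br
Why: Amine-mediated ortho-bromination of a phenol; the N-bromoamine formed in situ is delivered through a hydrogen bond to the hydroxyl, the two ortho carbons are equivalent, and the para carbon is flanked by two acetal groups; no hydrogen bromide is formed.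

Step 11
Reactants: 11 methyl rac-3-hydroxy-2-(ArB)propanoate; 14 2-bromo-3,5-bis(methoxymethoxy)phenol
Product: 15 methyl rac-3-[2-bromo-3,5-bis(methoxymethoxy)phenoxy]-2-(ArB)propanoate
Conditions: PPh3, DIAD, THF, 0 °C → rt
Reagents that add atoms: none
Why: Mitsunobu etherification; the ortho-bromophenol is acidic enough to protonate the betaine quickly, and its phenoxide displaces the oxyphosphonium group at the primary C2 by SN2, without involving the C3 centre.

Step 12
Reactants: 15 methyl rac-3-[2-bromo-3,5-bis(methoxymethoxy)phenoxy]-2-(ArB)propanoate
Product: 16 rac-3-[2-bromo-3,5-bis(methoxymethoxy)phenoxy]-2-(ArB)propanoic acid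
Conditions: LiOH·H2O, THF–MeOH–H2O, 0 °C → rt; then 1 M HCl, 0 °C, to pH 3, immediate extraction
Reagents that add atoms: lithium hydroxide, [Li+].[OH-]
Why: Saponification by acyl–oxygen cleavage; at low temperature, attack of hydroxide on the methyl ester should be faster than deprotonation at C3 and loss of the aryloxide, and the carboxylate formed no longer eliminates.

Step 13
Reactants: 16 rac-3-[2-bromo-3,5-bis(methoxymethoxy)phenoxy]-2-(ArB)propanoic acid
Product: 20 rac-5,7-bis(methoxymethoxy)-3-(ArB)-2,3-dihydro-4H-chromen-4-one, via lithium carboxylate 17 (not isolated), via aryllithium 18 (not isolated), via dilithium gem-diolate 19 (not isolated)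
Conditions: n-BuLi (2.1 equiv), THF, −100 °C → −20 °C; then aq. NH4Cl
Reagents that add atoms: none
Why: The first equivalent of n-BuLi removes the acid proton to give 17, and the second exchanges bromine for lithium at C4a to give 18, an aryllithium stabilised by the ether and acetal oxygens on either side. On warming, C4a attacks the carboxylate carbon in a 6-exo-trig closure of ring C (the C=O lies outside the forming ring) to give the gem-diolate 19, which cannot expel oxide and so cannot be attacked again; aqueous NH4Cl then releases ketone 20. The closest known reaction type is the Parham cycloacylation of 3-(2-bromoaryloxy)propanoic acids to chroman-4-ones with two equivalents of an alkyllithium. No stereocentre is made: C3 is carried through as the racemate. The step needs halogen–lithium exchange to be faster than deprotonation at C3 and faster than addition of n-BuLi to the carboxylate; exchange at a bromide flanked by two oxygens should be the fastest of the three at −100 °C, and no excess base is used. The carboxylate keeps the C3–H weakly acidic and thereby suppresses the elimination of aryloxide that an ester enolate would undergo. The site of closure is fixed by bromine, whereas a deprotonative lithiation would choose the carbon between the two acetal groups. The medium is never acidic, so the four acetals and both alkenes should pass unchanged.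

Step 14
Reactants: 20 rac-5,7-bis(methoxymethoxy)-3-(ArB)-2,3-dihydro-4H-chromen-4-one
Product: 24 5,7-bis(methoxymethoxy)-3-(ArB)-4H-chromen-4-one, via lithium enolate 21 (not isolated), via selenide 22 (not isolated), via selenoxide 23 (not isolated)
Conditions: LiN(SiMe3)2, THF, −78 °C; PhSeCl (1.05 equiv), −78 °C; then NaIO4, NaHCO3, THF–MeOH–H2O, 0 °C → rt
Reagents that add atoms: none
Why: α-Selenenylation and selenoxide syn-elimination; C3–H is the only enolisable hydrogen and is also benzylic, the enolate 21 takes up selenium far faster than the alkenes do at −78 °C, and the selenoxide 23 has β-hydrogens only at C2, so elimination can only give the C2=C3 bond; periodate forms no peracid that could epoxidise the prenyl group.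

Step 15
Reactants: 24 5,7-bis(methoxymethoxy)-3-(ArB)-4H-chromen-4-one
Product: 25 target
Conditions: 3 M aq. HCl, MeOH, 40 °C, monitored closely
Reagents that add atoms: none
Why: Acid-catalysed acetal exchange with methanol removes all four MOM groups; the oxocarbenium route of acetal cleavage is faster than protonation of the trisubstituted alkene, so short exposure to dilute acid should free the phenols before the prenyl group cyclises.

## Compound list

1 | 2,4-dihydroxybenzaldehyde | O=Cc1ccc(O)cc1O | starting material
2 | prenyl bromide (1-bromo-3-methylbut-2-ene) | CC(C)=CCBr | starting material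
3 | 2,4-dihydroxy-3-(3-methylbut-2-en-1-yl)benzaldehyde | O=Cc1ccc(O)c(CC=C(C)C)c1O | intermediate
4 | 2-hydroxy-3-(3-methylbut-2-en-1-yl)-4-[(3-methylbut-2-en-1-yl)oxy]benzaldehyde | O=Cc1ccc(OCC=C(C)C)c(CC=C(C)C)c1O | intermediate
5 | 2,4-dihydroxy-5-(2-methylbut-3-en-2-yl)-3-(3-methylbut-2-en-1-yl)benzaldehyde | O=Cc1cc(C(C)(C)C=C)c(O)c(CC=C(C)C)c1O | intermediate
6 | 2,4-bis(methoxymethoxy)-5-(2-methylbut-3-en-2-yl)-3-(3-methylbut-2-en-1-yl)benzaldehyde | O=Cc1cc(C(C)(C)C=C)c(OCOC)c(CC=C(C)C)c1OCOC | intermediate
7 | N-[2-(ArB)-1-(4-methylbenzenesulfonyl)ethenyl]formamide, alkene geometry undefined and of no consequence, formed as its potassium salt | O=CNC(=Cc1cc(C(C)(C)C=C)c(OCOC)c(CC=C(C)C)c1OCOC)S(=O)(=O)c1ccc(C)cc1 | intermediate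
8 | 2-(ArB)acetonitrile | N#CCc1cc(C(C)(C)C=C)c(OCOC)c(CC=C(C)C)c1OCOC | intermediate
9 | 2-(ArB)acetic acid | OC(=O)Cc1cc(C(C)(C)C=C)c(OCOC)c(CC=C(C)C)c1OCOC | intermediate
10 | methyl 2-(ArB)acetate | COC(=O)Cc1cc(C(C)(C)C=C)c(OCOC)c(CC=C(C)C)c1OCOC | intermediate
11 | methyl 3-hydroxy-2-(ArB)propanoate, racemic | COC(=O)C(CO)c1cc(C(C)(C)C=C)c(OCOC)c(CC=C(C)C)c1OCOC | intermediate
12 | phloroglucinol (benzene-1,3,5-triol) | Oc1cc(O)cc(O)c1 | starting material
13 | 3,5-bis(methoxymethoxy)phenol | COCOc1cc(O)cc(OCOC)c1 | intermediate
14 | 2-bromo-3,5-bis(methoxymethoxy)phenol | COCOc1cc(O)c(Br)c(OCOC)c1 | intermediate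
15 | methyl 3-[2-bromo-3,5-bis(methoxymethoxy)phenoxy]-2-(ArB)propanoate, racemic | COC(=O)C(COc1cc(OCOC)cc(OCOC)c1Br)c1cc(C(C)(C)C=C)c(OCOC)c(CC=C(C)C)c1OCOC | intermediate
16 | 3-[2-bromo-3,5-bis(methoxymethoxy)phenoxy]-2-(ArB)propanoic acid, racemic | OC(=O)C(COc1cc(OCOC)cc(OCOC)c1Br)c1cc(C(C)(C)C=C)c(OCOC)c(CC=C(C)C)c1OCOC | intermediate
17 | lithium 3-[2-bromo-3,5-bis(methoxymethoxy)phenoxy]-2-(ArB)propanoate, racemic | [Li+].[O-]C(=O)C(COc1cc(OCOC)cc(OCOC)c1Br)c1cc(C(C)(C)C=C)c(OCOC)c(CC=C(C)C)c1OCOC | intermediate
18 | lithium 3-[2-lithio-3,5-bis(methoxymethoxy)phenoxy]-2-(ArB)propanoate, racemic | [Li+].[O-]C(=O)C(COc1cc(OCOC)cc(OCOC)c1[Li])c1cc(C(C)(C)C=C)c(OCOC)c(CC=C(C)C)c1OCOC | intermediate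
19 | dilithium 5,7-bis(methoxymethoxy)-3-(ArB)chromane-4,4-diolate, racemic | [Li+].[Li+].[O-]C1([O-])c2c(OCOC)cc(OCOC)cc2OCC1c1cc(C(C)(C)C=C)c(OCOC)c(CC=C(C)C)c1OCOC | intermediate
20 | 5,7-bis(methoxymethoxy)-3-(ArB)-2,3-dihydro-4H-chromen-4-one, racemic | O=C1c2c(OCOC)cc(OCOC)cc2OCC1c1cc(C(C)(C)C=C)c(OCOC)c(CC=C(C)C)c1OCOC | intermediate
21 | lithium 5,7-bis(methoxymethoxy)-3-(ArB)-2H-chromen-4-olate | [Li+].[O-]C1=C(c2cc(C(C)(C)C=C)c(OCOC)c(CC=C(C)C)c2OCOC)COc2cc(OCOC)cc(OCOC)c12 | intermediate
22 | 5,7-bis(methoxymethoxy)-3-(ArB)-3-(phenylselanyl)-2,3-dihydro-4H-chromen-4-one, racemic | O=C1c2c(OCOC)cc(OCOC)cc2OCC1([Se]c1ccccc1)c1cc(C(C)(C)C=C)c(OCOC)c(CC=C(C)C)c1OCOC | intermediate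
23 | 5,7-bis(methoxymethoxy)-3-(ArB)-3-(phenylseleninyl)-2,3-dihydro-4H-chromen-4-one, mixture of stereoisomers | O=C1c2c(OCOC)cc(OCOC)cc2OCC1([Se](=O)c1ccccc1)c1cc(C(C)(C)C=C)c(OCOC)c(CC=C(C)C)c1OCOC | intermediate
24 | 5,7-bis(methoxymethoxy)-3-(ArB)-4H-chromen-4-one | C=CC(C)(C)c1cc(-c2coc3cc(OCOC)cc(OCOC)c3c2=O)c(OCOC)c(CC=C(C)C)c1OCOC | intermediate
25 | target | C=CC(C)(C)c1cc(-c2coc3cc(O)cc(O)c3c2=O)c(O)c(CC=C(C)C)c1O | target

## Step count and least certain steps

Total: 15 steps. Longest linear sequence: 13 steps (steps 1–8, then 11–15). The ring A branch (steps 9 and 10) joins at step 11.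

**Step 13 (key step).** The most likely failure is proton transfer from C3–H to the C4a–lithium centre through a six-membered transition state, or slow addition to the weakly electrophilic carboxylate. Either would lead, after work-up, to replacement of bromine by hydrogen or to loss of the aryloxide by elimination. Fallback within the same bond formation: 16 is coupled with N,O-dimethylhydroxylamine hydrochloride (EDC·HCl, HOBt, N-methylmorpholine, CH2Cl2, 0 °C) to the N-methoxy-N-methylamide F1. Treating F1 with t-BuLi (2 equiv) in THF at −100 °C should give bromine–lithium exchange and then attack of C4a on a far more electrophilic acceptor, whose chelated adduct cannot be attacked twice. Aqueous work-up should then release 20, where the route is rejoined.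

**Step 3.** The allyl–oxygen bond may ionise instead of rearranging, with loss of the prenyl group. The free ortho-(1,1-dimethylallyl)phenol may also rearrange further at this temperature or add its hydroxyl to the new alkene. Fallback: 4 is heated in N,N-diethylaniline at 180 °C with N,O-bis(trimethylsilyl)acetamide (3 equiv), so that each phenol is silylated as soon as it is present. The follow-up processes, which need the free C4 hydroxyl, are then shut off, and no acylating agent is present that could condense with the aldehyde. This gives the bis(trimethylsilyl) ether F2; methanolysis (K2CO3, MeOH, rt) returns to 5.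

**Step 11.** The activated β-hydroxy ester may dehydrate by deprotonation at C3 faster than the phenoxide substitutes at C2. Fallback: the dehydration is made deliberate and the C–O bond is formed by conjugate addition. 11 is converted with MsCl and Et3N (CH2Cl2, 0 °C) into the mesylate F3, which on warming to rt with excess Et3N eliminates to the 2-arylacrylate F4. Phenol 14 is then added to F4 with catalytic Cs2CO3 in concentrated MeCN solution at rt, rejoining the route at 15.

**Step 14.** Electrophilic selenium, or the selenenic acid released in the elimination, may add to the prenyl or vinyl group. Carbon–selenium bond formation at the fully substituted, hindered C3 may be slow, and the enolate may open ring C by expelling the O1 aryloxide if it is allowed to warm. Fallback without selenium: 20 is deprotonated with LiN(SiMe3)2 to the enolate 21 and silylated on oxygen with Me3SiCl (THF, −78 °C), where crowding at C3 does not matter, to give the trimethylsilyl enol ether F5. F5 is oxidised with DDQ and 2,6-lutidine (CH2Cl2, 0 °C → rt) to 24; the enol ether should react with the quinone much faster than the alkyl side chains do.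

**Step 15.** Acid may add the freed C2' or C4' hydroxyl across the prenyl double bond (chroman formation) before the hindered C4' acetal has been cleaved. Fallback that avoids protic acid: 24 is treated with Me3SiOTf and 2,2'-bipyridyl (MeCN, 0 °C → rt), which exchanges aryl MOM ethers for silyl ethers and gives the tetrakis(trimethylsilyl) ether F6. Adding water hydrolyses F6 at neutral pH to 25.

**Step 1.** O-alkylation, alkylation at C5 and double alkylation compete, so throughput to 3 is expected to be low, although the material is cheap. Fallback with built-in regiocontrol: 1 is etherified at the C4 hydroxyl with 3-chloro-3-methylbut-1-yne (K2CO3, KI, CuI cat., acetone, reflux) to the propargyl ether F7. F7 is semihydrogenated (H2, Pd on CaCO3 poisoned with Pb(OAc)2, quinoline, EtOAc) to the 1,1-dimethylallyl ether F8. Heating F8 in N,N-diethylaniline at 130–150 °C gives 3 by Claisen rearrangement; the chelated C2 hydroxyl directs the shift to C3, and the allylic transposition turns the tertiary ether into the linear prenyl group.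

## Further compounds

F1 | step 13 | N-methoxy-N-methyl-3-[2-bromo-3,5-bis(methoxymethoxy)phenoxy]-2-(ArB)propanamide, racemic | CON(C)C(=O)C(COc1cc(OCOC)cc(OCOC)c1Br)c1cc(C(C)(C)C=C)c(OCOC)c(CC=C(C)C)c1OCOC
F2 | step 3 | 5-(2-methylbut-3-en-2-yl)-3-(3-methylbut-2-en-1-yl)-2,4-bis(trimethylsilyloxy)benzaldehyde | O=Cc1cc(C(C)(C)C=C)c(O[Si](C)(C)C)c(CC=C(C)C)c1O[Si](C)(C)C
F3 | step 11 | methyl 3-(methanesulfonyloxy)-2-(ArB)propanoate, racemic | COC(=O)C(COS(C)(=O)=O)c1cc(C(C)(C)C=C)c(OCOC)c(CC=C(C)C)c1OCOC
F4 | step 11 | methyl 2-(ArB)prop-2-enoate | COC(=O)C(=C)c1cc(C(C)(C)C=C)c(OCOC)c(CC=C(C)C)c1OCOC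
F5 | step 14 | 5,7-bis(methoxymethoxy)-3-(ArB)-4-(trimethylsilyloxy)-2H-chromene | C[Si](C)(C)OC1=C(c2cc(C(C)(C)C=C)c(OCOC)c(CC=C(C)C)c2OCOC)COc2cc(OCOC)cc(OCOC)c12
F6 | step 15 | tetrakis(trimethylsilyl) ether of the target | C=CC(C)(C)c1cc(-c2coc3cc(O[Si](C)(C)C)cc(O[Si](C)(C)C)c3c2=O)c(O[Si](C)(C)C)c(CC=C(C)C)c1O[Si](C)(C)C
F7 | step 1 | 2-hydroxy-4-[(2-methylbut-3-yn-2-yl)oxy]benzaldehyde | O=Cc1ccc(OC(C)(C)C#C)cc1O
F8 | step 1 | 2-hydroxy-4-[(2-methylbut-3-en-2-yl)oxy]benzaldehyde | O=Cc1ccc(OC(C)(C)C=C)cc1O
A1 | alternative 1 | 4-(2-methylbut-3-en-2-yl)-2-(3-methylbut-2-en-1-yl)cyclohexane-1,3-dione, racemic and epimerisable | O=C1CCC(C(C)(C)C=C)C(=O)C1CC=C(C)C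
A2 | alternative 1 | methyl 3,3-dimethylpent-4-enoate | COC(=O)CC(C)(C)C=C
A3 | alternative 1 | 7-methylocta-1,6-dien-3-one | C=CC(=O)CCC=C(C)C
A4 | alternative 2 | tetrakis(methoxymethyl) ether of the target (identical with 24) | C=CC(C)(C)c1cc(-c2coc3cc(OCOC)cc(OCOC)c3c2=O)c(OCOC)c(CC=C(C)C)c1OCOC
A5 | alternative 2 | 4-[(E)-2-(ArB)ethenyl]morpholine | O1CCN(CC1)/C=C/c1cc(C(C)(C)C=C)c(OCOC)c(CC=C(C)C)c1OCOC
A6 | alternative 2 | 2-fluoro-4,6-bis(methoxymethoxy)benzoyl chloride | O=C(Cl)c1c(F)cc(OCOC)cc1OCOC
A7 | alternative 2 | 2-(ArB)acetaldehyde | O=CCc1cc(C(C)(C)C=C)c(OCOC)c(CC=C(C)C)c1OCOC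
A8 | alternative 3 | 4'-O-triisopropylsilyl-5,7-bis-O-methoxymethyl derivative of the target | C=CC(C)(C)c1cc(-c2coc3cc(OCOC)cc(OCOC)c3c2=O)c(O)c(CC=C(C)C)c1O[Si](C(C)C)(C(C)C)C(C)C
A9 | alternative 3 | (E)-1-[5,7-bis(methoxymethoxy)-4-oxo-4H-chromen-3-yl]-4-diazo-5,5-dimethylhepta-1,6-dien-3-one | [N-]=[N+]=C(C(=O)/C=C/c1coc2cc(OCOC)cc(OCOC)c2c1=O)C(C)(C)C=C
A10 | alternative 3 | triisopropyl[(5-methylhex-4-en-1-yn-1-yl)oxy]silane | CC(C)=CCC#CO[Si](C(C)C)(C(C)C)C(C)C
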